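**Retrosynthetic overview**
1. The butenolide comes last: C12–C13 by Stille coupling of an (E)-dienylstannane with 3-bromofuran-2(5H)-one; C8=C17 and C9–H by reductive 1,3-transposition of a Δ8(9)-17-al tosylhydrazone; C17 and C11–C12 are attached to a C9 ketone (bromoformylation, Stille).
2. Ring A: 3-OH/19-OAc ← 3-keto-19-ester ← one-pot [4+2] annulation of a ring-B ketimine with phenyl vinyl sulfone, which forms C1–C10 and C2–C3; the sulfone is then removed.
3. Ring B and absolute configuration: (S)-carvone (its C=O becomes C9, its ring methyl C20); C4–C5 by Michael addition of dimethyl methylmalonate; the C7 isopropenyl steers C5 (and through it C10) and is later deleted by dealkenylative hydrogenation.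
4. Ring order: ring B (carvone) → ring A (key step) → butenolide (brought in intact).
5. Enabling feature: in ring A the unsubstituted C1–C2 ethano bridge lies between C10, which is α to C9 (a ketone until the side chain is attached), and C3, which with C19 forms the two carboxyl carbons of a methylmalonate on quaternary C4; a vinyl acceptor therefore fits between a C10 enamine nucleophile and a C3 ester electrophile.

Key step: step 3

Remark: labdane numbering of the target is used for all intermediates (ring A = C1–C5, C10; ring B = C5–C10; C17 on C8; C18, C19 on C4; C20 on C10; C11/C12 vinylene; C13–C16 butenolide); centres that are erased later (C10 in 3 and 4, C2 in 8, the peroxy carbon in 10, C9 in 12 and 13) are left open or drawn as the expected epimer, and 16 and 23 are taken as purchasable.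

Step 1
Reactants: 1 dimethyl 2-methylmalonate; 2 (S)-(+)-carvone
Product: 3 dimethyl 2-methyl-2-[2-methyl-3-oxo-5-(prop-1-en-2-yl)cyclohexyl]malonate (malonyl carbon C4 on C5 trans to the C7 isopropenyl; C10 epimers)
Conditions: NaOMe (0.2 equiv), MeOH, 50 °C
Reagents that add atoms: none
Why: Base-catalysed Michael addition under equilibrating conditions, in which the methylmalonate anion should enter C5 axially on the face opposite the C7 isopropenyl group (5,7-trans); C4 is not yet stereogenic and C10 is erased in step 3.

Step 2
Reactants: 3 keto malonate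
Product: 4 N-cyclohexyl C9 ketimine of 3
Conditions: cyclohexylamine (1.5 equiv), p-TsOH·H2O (2 mol%), toluene, reflux, Dean–Stark; volatiles removed, used crude
Reagents that add atoms: cyclohexylamine NC1CCCCC1
Why: Acid-catalysed imine condensation with azeotropic removal of water; no stereocentre is set, and imine/secondary-enamine tautomerism makes the C10 epimers of 3 converge.

Step 3
Reactants: 4 ketimine; 5 phenyl vinyl sulfone
Product: 8 methyl 3,9-dioxo-2-(phenylsulfonyl)-7-(prop-1-en-2-yl)-4,10-dimethyl-trans-decalin-4-carboxylate (ring-A β-keto sulfone; C19 ester axial and cis to C20), via imine Michael adduct 6 (not isolated), via cyclised imine enolate 7 (not isolated)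
Conditions: 5 (1.05 equiv), THF, 55 °C; then t-BuOK (2.0 equiv), t-BuOH–THF, 25 → 50 °C; then 1 M aq. HCl–THF, 0 → 25 °C
Reagents that add atoms: water O
Why: Imine 4 reacts through its more substituted secondary enamine tautomer (C9=C10), whose C10 adds to the β-carbon of 5 in a compact aza-ene-type transition state with N–H transfer to C2 (C1–C10 bond, imine 6); t-BuOK then generates the α-sulfonyl carbanion at C2, which acylates on one of the two methyl esters of the methylmalonate unit (C2–C3 bond) to give the β-keto sulfone, held as enolate 7 until aqueous acid also hydrolyses the imine. The closest known reaction types are the Michael addition of imines of α-substituted cyclanones to electrophilic alkenes at the more substituted α-carbon and the sulfone Dieckmann (Claisen) acylation, together a Michael-initiated ring closure, that is, an anionic [4+2] annulation. Ring A is the only ring closed, and it closes 6-exo-trig by attack of C2 on the ester carbonyl C3. C10 is set by approach of 5 to the enamine face opposite the pseudoaxial C5 substituent, which puts C1 trans to C4 and so leads to the trans-decalin with axial C20; C4 is set by the choice between its two diastereotopic esters in a chair transition state that keeps the smaller ester axial (cis to C20) and the C18 methyl equatorial, avoiding a syn-diaxial methyl/methyl contact; C2 is epimerisable and is deleted in step 4. The step needs C10-over-C8 regioselectivity and must not lose the malonate: the first follows from the preference of secondary enamines for the more substituted tautomer, the second from forming C1–C10 under neutral conditions (a free C10 enolate could expel the methylmalonate anion by retro-Michael cleavage), after which C10 is quaternary and alkoxide equilibration funnels all anions to the enolisable β-keto sulfone, because Claisen products through C8 would be non-enolisable bridgehead 1,3-dicarbonyl systems that revert.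

Step 4
Reactants: 8 β-keto sulfone
Product: 9 methyl 3,9-dioxo-7-(prop-1-en-2-yl)-4,10-dimethyl-trans-decalin-4-carboxylate
Conditions: SmI2 (2.5 equiv), THF–MeOH, −78 °C
Reagents that add atoms: none
Why: Reductive desulfonylation of an α-sulfonyl ketone by single-electron transfer from SmI2 (ketyl, loss of sulfinate, protonation of the samarium enolate), which is much faster than reduction of the isolated C9 ketone; no stereocentre is set and the C2 centre disappears.

Step 5
Reactants: 9 diketo ester
Product: 11 methyl 3,9-dioxo-4,10-dimethyl-trans-decalin-4-carboxylate (C7 is CH2), via methoxy hydroperoxide 10 (not isolated)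
Conditions: O3, MeOH, −78 °C; then FeSO4·7H2O (1.2 equiv), PhSH (1.5 equiv), −78 → 25 °C
Reagents that add atoms: none
Why: Dealkenylative hydrogenation: Criegee ozonolysis in methanol gives α-methoxy hydroperoxide 10, divalent iron cleaves the O–O bond, β-scission of the alkoxy radical expels methyl acetate, and the secondary C7 radical takes hydrogen from thiophenol; C7 becomes a methylene group, so no stereocentre is set and the carvone control element is erased.

Step 6
Reactants: 11 diketo ester
Product: 12 3,9,19-triol (4,10-dimethyl-trans-decalin with 3-OH equatorial, C19 CH2OH axial, 9-OH)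
Conditions: LiAlH4 (4 equiv), THF, 0 → 65 °C; Fieser work-up
Reagents that add atoms: none
Why: Hydride reduction of both ketones and the ester, in which hydride should attack C3 axially from the face opposite the axial C19 and C20 groups to give the equatorial 3-hydroxyl cis to C19; the C9 carbinol configuration is immaterial because it is reoxidised in step 8.

Step 7
Reactants: 12 triol
Product: 13 3,19-cyclic carbonate 9-alcohol
Conditions: 1,1'-carbonyldiimidazole (1.1 equiv), THF, 25 → 50 °C
Reagents that add atoms: 1,1'-carbonyldiimidazole O=C(n1ccnc1)n1ccnc1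
Why: Carbonylation of the gauche 3,19-diol to the six-membered cyclic carbonate (primary C19 hydroxyl acylated first, then ring closure), which should leave the isolated hindered C9 hydroxyl free; no stereocentre is set.

Step 8
Reactants: 13 carbonate alcohol
Product: 14 3,19-cyclic carbonate 9-ketone
Conditions: Dess–Martin periodinane (1.3 equiv), CH2Cl2, 25 °C
Reagents that add atoms: none
Why: Dess–Martin oxidation of the only free secondary alcohol; no stereocentre is set.

Step 9
Reactants: 14 carbonate ketone
Product: 15 9-bromo-Δ8(9)-17-al 3,19-carbonate (β-bromo enal)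
Conditions: PBr3 (2.5 equiv), DMF (3 equiv), CHCl3, 0 → 60 °C; then ice-water
Reagents that add atoms: N,N-dimethylformamide CN(C)C=O; phosphorus tribromide BrP(Br)Br; water O
Why: Vilsmeier–Haack–Arnold bromoformylation, in which the ketone can enolise only towards C8 (C10 is quaternary), so C8 is formylated and the carbonyl carbon C9 becomes the vinylic bromide; no stereocentre is set.

Step 10
Reactants: 15 β-bromo enal; 16 (E)-1,2-bis(tributylstannyl)ethene
Product: 17 9-[(E)-2-(tributylstannyl)ethenyl]-Δ8(9)-17-al 3,19-carbonate
Conditions: 16 (2.5 equiv), Pd2(dba)3 (2.5 mol%), AsPh3 (10 mol%), NMP, 50 °C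
Reagents that add atoms: none
Why: Stille cross-coupling of the activated β-bromo enal with one tin terminus of excess 16, which should retain the E geometry and stop at mono-coupling; no stereocentre is set.

Step 11
Reactants: 17 stannyl dienal
Product: 18 (E)-tosylhydrazone of 17
Conditions: TsNHNH2 (1.05 equiv), THF, 25 °C
Reagents that add atoms: p-toluenesulfonohydrazide Cc1ccc(cc1)S(=O)(=O)NN
Why: Hydrazone condensation of the aldehyde, which is far faster than attack of the hydrazide on the carbonate; no stereocentre is set.

Step 12
Reactants: 18 tosylhydrazone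
Product: 20 8(17)-methylene 9-[(E)-2-(tributylstannyl)ethenyl] 3,19-carbonate (9-H axial), via allylic diazene 19 (not isolated)
Conditions: catecholborane (2 equiv), CHCl3, 0 °C; then NaOAc·3H2O (3 equiv), 60 °C
Reagents that add atoms: none
Why: Reductive 1,3-transposition of an α,β-unsaturated tosylhydrazone (1,2-hydride delivery, acetate-induced loss of sulfinate to diazene 19, retro-ene loss of N2), which moves the alkene to C8=C17 and should deliver hydrogen to C9 from the face opposite the axial C20 methyl, setting C9 with axial H and equatorial side chain.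

Step 13
Reactants: 20 carbonate
Product: 21 3,19-diol
Conditions: K2CO3 (0.3 equiv), MeOH, 25 °C
Reagents that add atoms: none
Why: Base-catalysed methanolysis (transesterification) of the cyclic carbonate, mild enough for the vinylstannane and the skipped diene; no stereocentre is set.

Step 14
Reactants: 21 diol
Product: 22 19-acetate 3-ol
Conditions: AcCl (1.1 equiv), 2,4,6-collidine (2 equiv), CH2Cl2, −78 °C
Reagents that add atoms: acetyl chloride CC(Cl)=O
Why: Kinetically selective acylation of the primary C19 hydroxyl over the hindered secondary C3 hydroxyl with an acyl chloride and a hindered pyridine base at low temperature; no stereocentre is set.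

Step 15
Reactants: 22 stannane; 23 3-bromofuran-2(5H)-one
Product: 24 target
Conditions: 23 (1.3 equiv), Pd2(dba)3 (5 mol%), AsPh3 (20 mol%), CuI (10 mol%), NMP, 25 → 40 °C
Reagents that add atoms: none
Why: Stille cross-coupling of the (E)-vinylstannane with the α-bromobutenolide under neutral conditions, which should retain the E geometry and tolerate the free hydroxyl, the acetate and the base-sensitive butenolide; no stereocentre is set.

**Compound list**
1 | dimethyl 2-methylmalonate | COC(=O)C(C)C(=O)OC | starting material
2 | (S)-(+)-carvone | CC1=CC[C@@H](CC1=O)C(C)=C | starting material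
3 | dimethyl 2-methyl-2-[2-methyl-3-oxo-5-(prop-1-en-2-yl)cyclohexyl]malonate (5,7-trans; C10 epimers) | O=C1C[C@@H](C(C)=C)C[C@H](C(C)(C(=O)OC)C(=O)OC)C1C | intermediate
4 | N-cyclohexyl C9 ketimine of 3 | C1CCCCC1N=C1C[C@@H](C(C)=C)C[C@H](C(C)(C(=O)OC)C(=O)OC)C1C | intermediate
5 | phenyl vinyl sulfone | C=CS(=O)(=O)c1ccccc1 | starting material
6 | C10-quaternary ketimine with 2-(phenylsulfonyl)ethyl arm trans to the C5 malonyl group | C1CCCCC1N=C1C[C@@H](C(C)=C)C[C@H](C(C)(C(=O)OC)C(=O)OC)[C@@]1(C)CCS(=O)(=O)c1ccccc1 | intermediate
7 | potassium enolate of the ring-A β-keto sulfone N-cyclohexyl ketimine | C1[C@@H](C(C)=C)C[C@@H]2[C@](C)(C(=O)OC)C([O-])=C(S(=O)(=O)c3ccccc3)C[C@@]2(C)C1=NC1CCCCC1.[K+] | intermediate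
8 | methyl 3,9-dioxo-2-(phenylsulfonyl)-7-(prop-1-en-2-yl)-4,10-dimethyl-trans-decalin-4-carboxylate (C19 ester axial; C2 drawn equatorial) | C1[C@@H](C(C)=C)C[C@@H]2[C@](C)(C(=O)OC)C(=O)[C@@H](S(=O)(=O)c3ccccc3)C[C@@]2(C)C1=O | intermediate
9 | methyl 3,9-dioxo-7-(prop-1-en-2-yl)-4,10-dimethyl-trans-decalin-4-carboxylate | C1[C@@H](C(C)=C)C[C@@H]2[C@](C)(C(=O)OC)C(=O)CC[C@@]2(C)C1=O | intermediate
10 | α-methoxy hydroperoxide at the former isopropenyl carbon of 9 | C1[C@@H](C(C)(OC)OO)C[C@@H]2[C@](C)(C(=O)OC)C(=O)CC[C@@]2(C)C1=O | intermediate
11 | methyl 3,9-dioxo-4,10-dimethyl-trans-decalin-4-carboxylate | C1CC[C@@H]2[C@](C)(C(=O)OC)C(=O)CC[C@@]2(C)C1=O | intermediate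
12 | 3,9,19-triol | C1CC[C@@H]2[C@](C)(CO)[C@H](O)CC[C@@]2(C)[C@@H]1O | intermediate
13 | 3,19-cyclic carbonate 9-alcohol | C1CC[C@@H]2[C@](C)(COC(=O)O3)[C@H]3CC[C@@]2(C)[C@@H]1O | intermediate
14 | 3,19-cyclic carbonate 9-ketone | C1CC[C@@H]2[C@](C)(COC(=O)O3)[C@H]3CC[C@@]2(C)C1=O | intermediate
15 | 9-bromo-Δ8(9)-17-al 3,19-carbonate | O=CC=1CC[C@@H]2[C@](C)(COC(=O)O3)[C@H]3CC[C@@]2(C)C=1Br | intermediate
16 | (E)-1,2-bis(tributylstannyl)ethene | CCCC[Sn](CCCC)(CCCC)/C=C/[Sn](CCCC)(CCCC)CCCC | starting material
17 | 9-[(E)-2-(tributylstannyl)ethenyl]-Δ8(9)-17-al 3,19-carbonate | O=CC=1CC[C@@H]2[C@](C)(COC(=O)O3)[C@H]3CC[C@@]2(C)C=1/C=C/[Sn](CCCC)(CCCC)CCCC | intermediate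
18 | (E)-tosylhydrazone of 17 | Cc1ccc(cc1)S(=O)(=O)N/N=C/C=1CC[C@@H]2[C@](C)(COC(=O)O3)[C@H]3CC[C@@]2(C)C=1\C=C\[Sn](CCCC)(CCCC)CCCC | intermediate
19 | allylic diazene (C17H2–N=NH on C8) | N=NCC=1CC[C@@H]2[C@](C)(COC(=O)O3)[C@H]3CC[C@@]2(C)C=1/C=C/[Sn](CCCC)(CCCC)CCCC | intermediate
20 | 8(17)-methylene 9-[(E)-2-(tributylstannyl)ethenyl] 3,19-carbonate | C=C1CC[C@@H]2[C@](C)(COC(=O)O3)[C@H]3CC[C@@]2(C)[C@@H]1/C=C/[Sn](CCCC)(CCCC)CCCC | intermediate
21 | 3,19-diol of 20 | C=C1CC[C@@H]2[C@](C)(CO)[C@H](O)CC[C@@]2(C)[C@@H]1/C=C/[Sn](CCCC)(CCCC)CCCC | intermediate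
22 | 19-acetate 3-ol | C=C1CC[C@@H]2[C@](C)(COC(C)=O)[C@H](O)CC[C@@]2(C)[C@@H]1/C=C/[Sn](CCCC)(CCCC)CCCC | intermediate
23 | 3-bromofuran-2(5H)-one | O=C1OCC=C1Br | starting material
24 | 19-acetoxy-3-hydroxy-ent-labda-8(17),11E,13-trien-16,15-olide (3-OH equatorial, cis to C19) | C=C1CC[C@@H]2[C@](C)(COC(C)=O)[C@H](O)CC[C@@]2(C)[C@@H]1/C=C/C1=CCOC1=O | target

Total steps: 15. Longest linear sequence: 15 steps (2 → 24).

**Steps most likely to fail**

Step 3. The aza-ene alkylation may stall at the congested C10 or be diverted to C8 through the less substituted enamine, and the base stage may close the ring incompletely. The fallback is a regiodefined enolate route that sets out from 3 and returns at 8. Thermodynamic silylation of 3 (Me3SiCl, NaI, Et3N, MeCN) should give the tetrasubstituted trimethylsilyl enol ether F1. t-BuOK in THF at −78 °C should release the potassium C10 enolate F2, which is trapped cold with 5 (to outrun retro-Michael loss of the malonate) to give the α-sulfonyl carbanion F3. On warming, F3 should undergo the same Dieckmann closure, and acidic work-up should give 8.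

Step 1. The conjugate addition may stop at an unfavourable equilibrium (retro-Michael at the crowded quaternary centre), or the adduct may be drained by intramolecular Claisen condensation under alkoxide. The fallback is a Lewis acid route that sets out from 1 and returns at 3. O-silylation of 1 (Me3SiOTf, Et3N, Et2O) should give the ketene silyl acetal F4. F4 is added to 2 in a TiCl4-promoted Mukaiyama–Michael reaction (CH2Cl2, −78 °C), which is irreversible and should follow the same axial approach anti to the isopropenyl group, giving 3 after aqueous work-up.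

Step 12. The borane may over-reduce or hydroborate, the vinylstannane may be protodestannylated during the warm acetate stage, or sulfinate elimination may be incomplete. The fallback reaches the same diazene by a Mitsunobu route that sets out from 17 and returns at 20. Luche reduction (NaBH4, CeCl3·7H2O, MeOH, 0 °C) should give the primary allylic alcohol F5. Mitsunobu displacement with 2-nitrobenzenesulfonylhydrazide (PPh3, DEAD, THF, −30 °C) should give the N-allyl sulfonylhydrazine F6. On warming to 25 °C under neutral conditions, F6 should lose the sulfinate to give diazene 19 and then N2 to give 20.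

**Further compounds**
F1 | step 3 | trimethylsilyl enol ether of 3 (C9=C10) | C[Si](C)(C)OC1=C(C)[C@@H](C(C)(C(=O)OC)C(=O)OC)C[C@H](C(C)=C)C1
F2 | step 3 | potassium C10 enolate of 3 | [K+].[O-]C1=C(C)[C@@H](C(C)(C(=O)OC)C(=O)OC)C[C@H](C(C)=C)C1
F3 | step 3 | potassium α-sulfonyl carbanion of the C10-alkylated ketone | [K+].O=C1C[C@@H](C(C)=C)C[C@H](C(C)(C(=O)OC)C(=O)OC)[C@@]1(C)C[CH-]S(=O)(=O)c1ccccc1
F4 | step 1 | methyl (Z)-3-methoxy-2-methyl-3-(trimethylsilyloxy)prop-2-enoate (either geometry serves) | COC(=O)/C(C)=C(/OC)O[Si](C)(C)C
F5 | step 12 | Δ8(9)-17-ol of 17 (primary allylic alcohol) | OCC=1CC[C@@H]2[C@](C)(COC(=O)O3)[C@H]3CC[C@@]2(C)C=1/C=C/[Sn](CCCC)(CCCC)CCCC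
F6 | step 12 | N-allyl-N-(2-nitrophenylsulfonyl)hydrazine from F5 | NN(CC=1CC[C@@H]2[C@](C)(COC(=O)O3)[C@H]3CC[C@@]2(C)C=1/C=C/[Sn](CCCC)(CCCC)CCCC)S(=O)(=O)c1ccccc1[N+](=O)[O-]
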